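Assumption: eicosanoid numbering is used (C1 = lactone C=O, C5 = lactone CH–O, C6–C8 = cyclopropane; unprimed = 9-hydroxy half, primed = Δ9′ half), and the biogenesis is presumed to be (i) cation-triggered homoallyl→cyclopropylcarbinyl closure with carboxyl capture at C5, then (ii) hydrative union of two vinyl-epoxide-level C20 units (O12′ opens the 11,12-epoxide at C11, the C9′–C11′ allyl cation is captured by the Δ9 olefin, water adds at C9).

## Retrosynthetic overview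

1. Oxolane last: C10–C11′ bond by allyl-cation/olefin (Prins-type) closure of bis-allylic ether 20, water terminating at C9 (sets C10, C11′, C9).
2. Ether 20: C11–O bond from vinyl epoxide 15 (11S,12S) and alcohol 19 (12′R) by Pd/borane allylic etherification with retention.
3. 15 and 19 (via 18): Julia–Kocienski union of one cyclopropyl-lactone sulfone 8 with the enantiomeric Sharpless-derived epoxy aldehydes 14 and 17.
4. Cyclopropane and δ-lactone in one step: epoxide-triggered homoallyl→cyclopropylcarbinyl/lactonisation cascade of Z-epoxy ester 5 (from (S)-epichlorohydrin).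
5. Ring order: cyclopropane + δ-lactone (step 3, made once, used for both halves), then oxolane (step 16).

## Route

Step 1
Reactants: 1 tert-butyl hex-5-ynoate; 2 (S)-epichlorohydrin
Product: 4 tert-butyl 7-[(2S)-oxiran-2-yl]hept-5-ynoate, via chlorohydrin 3 (not isolated)
Conditions: n-BuLi (1.0 equiv), THF, −78 °C; BF3·OEt2, then 2, −78 °C; then aq. NaOH, rt
Reagents that add atoms: none
Why: Yamaguchi–Hirao alkynylation opens the BF3-activated epoxide at its CH2 terminus and an intramolecular Williamson closure then forms the new epoxide on the former CH2Cl side; the C–O bond of the stereocentre is never broken, so (S) is carried over.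

Step 2
Reactants: 4 tert-butyl 7-[(2S)-oxiran-2-yl]hept-5-ynoate
Product: 5 tert-butyl (5Z)-7-[(2S)-oxiran-2-yl]hept-5-enoate
Conditions: H2 (1 atm), Lindlar catalyst, quinoline, EtOAc, rt
Reagents that add atoms: none
Why: Lindlar semihydrogenation adds H2 syn to give the Z-olefin, leaving epoxide and ester untouched.

Step 3
Reactants: 5 tert-butyl (5Z)-7-[(2S)-oxiran-2-yl]hept-5-enoate
Product: 6 (6R)-6-[(1S,2S)-2-(hydroxymethyl)cyclopropyl]oxan-2-one
Conditions: BF3·OEt2 (0.3 equiv), CH2Cl2 (0.01 M), −78 → −40 °C; aq. NaHCO3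
Reagents that add atoms: none
Why: Proposed new method: BF3 activates the terminal epoxide, the Z-olefin attacks C8 from the back (homoallyl→cyclopropylcarbinyl participation, inversion, giving 8S), the less crowded transition state places C5 and C9 trans on the new ring (6S), and the tert-butyl ester carbonyl adds to C5 anti to the new C6–C8 bond (Z-olefin gives 5R) before losing isobutene; closest known reaction types are the i-steroid (homoallyl/cyclopropylcarbinyl) rearrangement and Lewis-acid epoxide-initiated cation–olefin cyclisation with ester termination.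

Step 4
Reactants: 6 (6R)-6-[(1S,2S)-2-(hydroxymethyl)cyclopropyl]oxan-2-one
Product: 7 (6R)-6-[(1S,2S)-2-{[(1-phenyl-1H-tetrazol-5-yl)sulfanyl]methyl}cyclopropyl]oxan-2-one
Conditions: PT-SH, PPh3, DIAD, THF, 0 °C → rt
Reagents that add atoms: 1-phenyl-1H-tetrazole-5-thiol, Sc1nnnn1-c1ccccc1
Why: Mitsunobu thioetherification at the primary cyclopropylmethyl carbon (SN2, no stereocentre involved, no ring opening with a soft thiolate).

Step 5
Reactants: 7 (6R)-6-[(1S,2S)-2-{[(1-phenyl-1H-tetrazol-5-yl)sulfanyl]methyl}cyclopropyl]oxan-2-one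
Product: 8 (6R)-6-[(1S,2S)-2-{[(1-phenyl-1H-tetrazol-5-yl)sulfonyl]methyl}cyclopropyl]oxan-2-one
Conditions: 30% H2O2, (NH4)6Mo7O24·4H2O (10 mol%), EtOH, 0 °C → rt
Reagents that add atoms: hydrogen peroxide, OO
Why: Molybdate-catalysed sulfide-to-sulfone oxidation is chemoselective for sulfur; lactone and cyclopropane are inert.

Step 6
Reactants: 9 (3Z,6Z)-nona-3,6-dien-1-ol
Product: 11 ethyl (2E,5Z,8Z)-undeca-2,5,8-trienoate, via dienal 10 (not isolated)
Conditions: Dess–Martin periodinane, CH2Cl2, 0 °C; then Ph3P=CHCO2Et (2.5 equiv), 0 °C → rt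
Reagents that add atoms: ethyl (triphenylphosphoranylidene)acetate, CCOC(=O)C=P(c1ccccc1)(c1ccccc1)c1ccccc1
Why: Tandem Dess–Martin oxidation/Wittig olefination traps the isomerisation-prone β,γ-unsaturated aldehyde at once, and the stabilised ylide gives the 2E-enoate.

Step 7
Reactants: 11 ethyl (2E,5Z,8Z)-undeca-2,5,8-trienoate
Product: 12 (2E,5Z,8Z)-undeca-2,5,8-trien-1-ol
Conditions: DIBAL-H (2.2 equiv), CH2Cl2, −78 °C; Rochelle salt
Reagents that add atoms: none
Why: DIBAL 1,2-reduction of the enoate gives the allylic alcohol without touching the skipped Z-olefins.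

Step 8
Reactants: 12 (2E,5Z,8Z)-undeca-2,5,8-trien-1-ol
Product: 13 [(2S,3S)-3-[(2Z,5Z)-octa-2,5-dien-1-yl]oxiran-2-yl]methanol
Conditions: Ti(OiPr)4 (10 mol%), L-(+)-DET (12 mol%), TBHP, 4 Å MS, CH2Cl2, −20 °C
Reagents that add atoms: tert-butyl hydroperoxide, CC(C)(C)OO
Why: Sharpless asymmetric epoxidation is directed to the allylic olefin only, and L-(+)-tartrate delivers oxygen to give the (2S,3S) trans-epoxide (future C11, C12).

Step 9
Reactants: 13 [(2S,3S)-3-[(2Z,5Z)-octa-2,5-dien-1-yl]oxiran-2-yl]methanol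
Product: 14 (2R,3S)-3-[(2Z,5Z)-octa-2,5-dien-1-yl]oxirane-2-carbaldehyde
Conditions: PhI(OAc)2, TEMPO (10 mol%), CH2Cl2, rt
Reagents that add atoms: none
Why: TEMPO/PhI(OAc)2 oxidation of the primary alcohol gives the epoxy aldehyde without epimerisation (the descriptor at C2 changes by CIP priority only).

Step 10
Reactants: 8 (6R)-6-[(1S,2S)-2-{[(1-phenyl-1H-tetrazol-5-yl)sulfonyl]methyl}cyclopropyl]oxan-2-one; 14 (2R,3S)-3-[(2Z,5Z)-octa-2,5-dien-1-yl]oxirane-2-carbaldehyde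
Product: 15 (6R)-6-[(1S,2R)-2-{(E)-2-[(2S,3S)-3-[(2Z,5Z)-octa-2,5-dien-1-yl]oxiran-2-yl]ethenyl}cyclopropyl]oxan-2-one
Conditions: KHMDS (1.05 equiv, added to 8 + 14), DME, −60 °C → rt
Reagents that add atoms: none
Why: Julia–Kocienski olefination under Barbier conditions (sulfone α-H is far more acidic than lactone α-H) gives the E-Δ9 olefin via Smiles rearrangement/anti elimination, with the epoxide centres (11S,12S) untouched.

Step 11
Reactants: 12 (2E,5Z,8Z)-undeca-2,5,8-trien-1-ol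
Product: 16 [(2R,3R)-3-[(2Z,5Z)-octa-2,5-dien-1-yl]oxiran-2-yl]methanol
Conditions: Ti(OiPr)4 (10 mol%), D-(−)-DET (12 mol%), TBHP, 4 Å MS, CH2Cl2, −20 °C
Reagents that add atoms: tert-butyl hydroperoxide, CC(C)(C)OO
Why: Sharpless asymmetric epoxidation with D-(−)-tartrate gives the enantiomeric (2R,3R) epoxide, which supplies the 12′R centre of the primed half.

Step 12
Reactants: 16 [(2R,3R)-3-[(2Z,5Z)-octa-2,5-dien-1-yl]oxiran-2-yl]methanol
Product: 17 (2S,3R)-3-[(2Z,5Z)-octa-2,5-dien-1-yl]oxirane-2-carbaldehyde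
Conditions: PhI(OAc)2, TEMPO (10 mol%), CH2Cl2, rt
Reagents that add atoms: none
Why: TEMPO/PhI(OAc)2 oxidation as in step 9, stereocentres untouched.

Step 13
Reactants: 8 (6R)-6-[(1S,2S)-2-{[(1-phenyl-1H-tetrazol-5-yl)sulfonyl]methyl}cyclopropyl]oxan-2-one; 17 (2S,3R)-3-[(2Z,5Z)-octa-2,5-dien-1-yl]oxirane-2-carbaldehyde
Product: 18 (6R)-6-[(1S,2R)-2-{(E)-2-[(2R,3R)-3-[(2Z,5Z)-octa-2,5-dien-1-yl]oxiran-2-yl]ethenyl}cyclopropyl]oxan-2-one
Conditions: KHMDS (1.05 equiv, added to 8 + 17), DME, −60 °C → rt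
Reagents that add atoms: none
Why: Julia–Kocienski olefination as in step 10 gives the E-olefin with the (11′R,12′R) epoxide intact.

Step 14
Reactants: 18 (6R)-6-[(1S,2R)-2-{(E)-2-[(2R,3R)-3-[(2Z,5Z)-octa-2,5-dien-1-yl]oxiran-2-yl]ethenyl}cyclopropyl]oxan-2-one
Product: 19 (6R)-6-[(1S,2S)-2-[(2E,4R,6Z,9Z)-4-hydroxy-1-methoxydodeca-2,6,9-trien-1-yl]cyclopropyl]oxan-2-one (both C9′ epimers, used together)
Conditions: PPTS (5 mol%), MeOH, −20 → 0 °C
Reagents that add atoms: methanol, CO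
Why: Acid-catalysed SN1/SN2′ methanolysis of the vinyl epoxide puts methanol on the cyclopropyl-stabilised allyl terminus C9′ (as water does in constanolactone formation), giving the E-Δ10′ olefin and freeing the untouched 12′R hydroxyl; C9′ is ionised again in step 16, so its configuration is irrelevant.

Step 15
Reactants: 15 (6R)-6-[(1S,2R)-2-{(E)-2-[(2S,3S)-3-[(2Z,5Z)-octa-2,5-dien-1-yl]oxiran-2-yl]ethenyl}cyclopropyl]oxan-2-one; 19 (6R)-6-[(1S,2S)-2-[(2E,4R,6Z,9Z)-4-hydroxy-1-methoxydodeca-2,6,9-trien-1-yl]cyclopropyl]oxan-2-one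
Product: 20 bis-allylic ether, (6R)-6-[(1S,2R)-2-{(1E,3S,4S,6Z,9Z)-4-hydroxy-3-{[(2E,4R,6Z,9Z)-1-methoxy-1-{(1S,2S)-2-[(2R)-6-oxooxan-2-yl]cyclopropyl}dodeca-2,6,9-trien-4-yl]oxy}dodeca-1,6,9-trien-1-yl}cyclopropyl]oxan-2-one (C11–O–C12′; 11S,12S,12′R; C9′ epimers)
Conditions: Pd2(dba)3·CHCl3 (2.5 mol%), dppf (6 mol%), Et3B (10 mol%), CH2Cl2, rt; 19 (1.5 equiv), slow addition of 15
Reagents that add atoms: none
Why: Tsuji–Trost allylic etherification of a vinyl epoxide with borane co-catalysis: Pd(0) ionises C11–O with inversion and the boron-bound alkoxide delivers the alcohol to the proximal terminus C11 anti to Pd, so the 1,2-adduct forms with net retention (11S), the E-Δ9 olefin and the free 12S hydroxyl.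

Step 16
Reactants: 20 bis-allylic ether (C11–O–C12′)
Product: 21 CNP0273074.1 (5R,6S,8S,9R,10R,11S,12S,14Z,17Z; 5′R,6′S,8′R,9′E,11′S,12′R,14′Z,17′Z)
Conditions: PPTS (20 mol%), HFIP–H2O (10:1), 0.002 M, 0 °C → rt
Reagents that add atoms: water, O
Why: Proposed new method: mild acid in HFIP ionises the doubly activated (cyclopropylcarbinyl and allylic) C9′–OMe faster than the β-hydroxylated C11–O tether, the W-shaped C9′–C11′ allyl cation is trapped at C11′ by C10 of the tethered vinylcyclopropane through a five-membered envelope transition state in which each new substituent goes anti to its resident neighbour at C11 and C12′ (already trans across oxygen, hence the all-trans 10R,11′S oxolane with Δ9′ kept E), and the bisected cyclopropylcarbinyl cation at C9 is captured by water from the ring-CH2 (C7) side to give 9R, while reversible O-alkylation by the 12-OH re-ionises and funnels into the irreversible C–C closure; closest known reaction types are Prins-type cation–olefin cyclisation of allyl cations and solvolytic capture of cyclopropylcarbinyl cations.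

## Compound list

1 | tert-butyl hex-5-ynoate | C#CCCCC(=O)OC(C)(C)C | starting material
2 | (S)-epichlorohydrin, (2S)-2-(chloromethyl)oxirane | ClC[C@@H]1CO1 | starting material
3 | tert-butyl (8S)-9-chloro-8-hydroxynon-5-ynoate | ClC[C@@H](O)CC#CCCCC(=O)OC(C)(C)C | intermediate
4 | tert-butyl 7-[(2S)-oxiran-2-yl]hept-5-ynoate | CC(C)(C)OC(=O)CCCC#CC[C@H]1CO1 | intermediate
5 | tert-butyl (5Z)-7-[(2S)-oxiran-2-yl]hept-5-enoate | CC(C)(C)OC(=O)CCC/C=C\C[C@H]1CO1 | intermediate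
6 | (6R)-6-[(1S,2S)-2-(hydroxymethyl)cyclopropyl]oxan-2-one | OC[C@H]1C[C@@H]1[C@H]1CCCC(=O)O1 | intermediate
7 | (6R)-6-[(1S,2S)-2-{[(1-phenyl-1H-tetrazol-5-yl)sulfanyl]methyl}cyclopropyl]oxan-2-one | c1ccccc1-n1nnnc1SC[C@H]1C[C@@H]1[C@H]1CCCC(=O)O1 | intermediate
8 | (6R)-6-[(1S,2S)-2-{[(1-phenyl-1H-tetrazol-5-yl)sulfonyl]methyl}cyclopropyl]oxan-2-one | c1ccccc1-n1nnnc1S(=O)(=O)C[C@H]1C[C@@H]1[C@H]1CCCC(=O)O1 | intermediate
9 | (3Z,6Z)-nona-3,6-dien-1-ol | CC/C=C\C/C=C\CCO | starting material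
10 | (3Z,6Z)-nona-3,6-dienal | CC/C=C\C/C=C\CC=O | intermediate
11 | ethyl (2E,5Z,8Z)-undeca-2,5,8-trienoate | CC/C=C\C/C=C\C/C=C/C(=O)OCC | intermediate
12 | (2E,5Z,8Z)-undeca-2,5,8-trien-1-ol | CC/C=C\C/C=C\C/C=C/CO | intermediate
13 | [(2S,3S)-3-[(2Z,5Z)-octa-2,5-dien-1-yl]oxiran-2-yl]methanol | CC/C=C\C/C=C\C[C@@H]1O[C@H]1CO | intermediate
14 | (2R,3S)-3-[(2Z,5Z)-octa-2,5-dien-1-yl]oxirane-2-carbaldehyde | CC/C=C\C/C=C\C[C@@H]1O[C@H]1C=O | intermediate
15 | (6R)-6-[(1S,2R)-2-{(E)-2-[(2S,3S)-3-[(2Z,5Z)-octa-2,5-dien-1-yl]oxiran-2-yl]ethenyl}cyclopropyl]oxan-2-one | CC/C=C\C/C=C\C[C@@H]1O[C@H]1/C=C/[C@H]1C[C@@H]1[C@H]1CCCC(=O)O1 | intermediate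
16 | [(2R,3R)-3-[(2Z,5Z)-octa-2,5-dien-1-yl]oxiran-2-yl]methanol | CC/C=C\C/C=C\C[C@H]1O[C@@H]1CO | intermediate
17 | (2S,3R)-3-[(2Z,5Z)-octa-2,5-dien-1-yl]oxirane-2-carbaldehyde | CC/C=C\C/C=C\C[C@H]1O[C@@H]1C=O | intermediate
18 | (6R)-6-[(1S,2R)-2-{(E)-2-[(2R,3R)-3-[(2Z,5Z)-octa-2,5-dien-1-yl]oxiran-2-yl]ethenyl}cyclopropyl]oxan-2-one | CC/C=C\C/C=C\C[C@H]1O[C@@H]1/C=C/[C@H]1C[C@@H]1[C@H]1CCCC(=O)O1 | intermediate
19 | (6R)-6-[(1S,2S)-2-[(2E,4R,6Z,9Z)-4-hydroxy-1-methoxydodeca-2,6,9-trien-1-yl]cyclopropyl]oxan-2-one, C9′ epimers | CC/C=C\C/C=C\C[C@@H](O)/C=C/C(OC)[C@H]1C[C@@H]1[C@H]1CCCC(=O)O1 | intermediate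
20 | bis-allylic ether C11–O–C12′ (11S,12S,12′R; C9′ epimers), name as in step 15 | CC/C=C\C/C=C\C[C@H](O)[C@@H](O[C@H](C/C=C\C/C=C\CC)/C=C/C(OC)[C@H]1C[C@@H]1[C@H]1CCCC(=O)O1)/C=C/[C@H]1C[C@@H]1[C@H]1CCCC(=O)O1 | intermediate
21 | CNP0273074.1, all-trans 2,3,4,5-tetrasubstituted oxolane (5R,6S,8S,9R,10R,11S,12S; 5′R,6′S,8′R,11′S,12′R) | CC/C=C\C/C=C\C[C@H](O)[C@H]1O[C@H](C/C=C\C/C=C\CC)[C@@H](/C=C/[C@H]2C[C@@H]2[C@H]2CCCC(=O)O2)[C@@H]1[C@H](O)[C@H]1C[C@@H]1[C@H]1CCCC(=O)O1 | target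

## Summary

Total step count: 16. Longest linear sequence: 9 (steps 1–5, 13, 14, 15, 16).

The three steps most likely to fail:

**Step 16 (oxolane closure).** The risks are the facial selectivity of water capture at C9 and competing ionisation of the C11–O tether. The fallback sets out from 20 and comes back at 21. The 12-OH of 20 is silylated (TBSOTf, 2,6-lutidine) to the 12-O-TBS bis-allylic ether F1. The same acid/HFIP cyclisation then gives the 12-O-TBS oxolane carbinol F2 as a C9 epimer mixture, with the 12-oxygen no longer able to intercept either cation. Dess–Martin oxidation converts both epimers into the single cyclopropyl ketone F3. Reagent-controlled reduction (the enantiomer of Me-CBS that furnishes 9R, catecholborane, −78 °C, the oxolane arm acting as the large group) gives the 9R carbinol F4, and HF·pyridine removes the silyl group to give 21. C9 is thus set by ketone reduction instead of cation capture.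

**Step 15 (Pd/borane etherification with a hindered secondary alcohol).** The fallback sets out from 16 (with 15 and 6) and comes back at 21. It uses a small nucleophile and builds the primed arm afterwards. Appel chlorination of 16 (PPh3, CCl4) gives (2S,3R)-2-(chloromethyl)-3-[(2Z,5Z)-octa-2,5-dien-1-yl]oxirane F5. Base-induced fragmentation (LDA, 3 equiv, THF, −40 °C) gives (3R,5Z,8Z)-undeca-5,8-dien-1-yn-3-ol F6. The same Pd/Et3B reaction of 15 with F6 gives the propargylic ether F7. Hydrozirconation (Cp2Zr(H)Cl), transmetalation (Me2Zn) and addition to (1S,2S)-2-[(2R)-6-oxooxan-2-yl]cyclopropane-1-carbaldehyde F8 (from 6, PhI(OAc)2/TEMPO) gives the 9′-hydroxy bis-allylic ether F9 (C9′ epimers). F9 ionises directly under the step 16 conditions to give 21.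

**Step 3 (epoxide-triggered cyclopropanation/lactonisation).** The risks are Meinwald rearrangement and opening at the wrong carbon. The fallback sets out from 3 (isolated by leaving out the NaOH in step 1) and comes back at 7. Lindlar reduction of 3 gives tert-butyl (5Z,8S)-9-chloro-8-hydroxynon-5-enoate F10. Its only leaving group is then placed at C8 (Tf2O, 2,6-di-tert-butyl-4-methylpyridine, CH2Cl2, −78 → 0 °C), so the same π-participation/lactonisation with inversion gives (6R)-6-[(1S,2S)-2-(chloromethyl)cyclopropyl]oxan-2-one F11. Displacement with PT-SH/K2CO3 in DMF gives sulfide 7.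

## Further compounds

F1 | step 16 | 12-O-TBS ether of 20 | CC/C=C\C/C=C\C[C@H](O[Si](C)(C)C(C)(C)C)[C@@H](O[C@H](C/C=C\C/C=C\CC)/C=C/C(OC)[C@H]1C[C@@H]1[C@H]1CCCC(=O)O1)/C=C/[C@H]1C[C@@H]1[C@H]1CCCC(=O)O1
F2 | step 16 | 12-O-TBS derivative of 21, C9 epimers | CC/C=C\C/C=C\C[C@H](O[Si](C)(C)C(C)(C)C)[C@H]1O[C@H](C/C=C\C/C=C\CC)[C@@H](/C=C/[C@H]2C[C@@H]2[C@H]2CCCC(=O)O2)[C@@H]1C(O)[C@H]1C[C@@H]1[C@H]1CCCC(=O)O1
F3 | step 16 | 12-O-TBS 9-ketone | CC/C=C\C/C=C\C[C@H](O[Si](C)(C)C(C)(C)C)[C@H]1O[C@H](C/C=C\C/C=C\CC)[C@@H](/C=C/[C@H]2C[C@@H]2[C@H]2CCCC(=O)O2)[C@@H]1C(=O)[C@H]1C[C@@H]1[C@H]1CCCC(=O)O1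
F4 | step 16 | 12-O-TBS derivative of 21, 9R | CC/C=C\C/C=C\C[C@H](O[Si](C)(C)C(C)(C)C)[C@H]1O[C@H](C/C=C\C/C=C\CC)[C@@H](/C=C/[C@H]2C[C@@H]2[C@H]2CCCC(=O)O2)[C@@H]1[C@H](O)[C@H]1C[C@@H]1[C@H]1CCCC(=O)O1
F5 | step 15 | (2S,3R)-2-(chloromethyl)-3-[(2Z,5Z)-octa-2,5-dien-1-yl]oxirane | CC/C=C\C/C=C\C[C@H]1O[C@@H]1CCl
F6 | step 15 | (3R,5Z,8Z)-undeca-5,8-dien-1-yn-3-ol | CC/C=C\C/C=C\C[C@@H](O)C#C
F7 | step 15 | propargylic ether of ring-opened 15 (11S,12S,12′R) | CC/C=C\C/C=C\C[C@H](O)[C@@H](O[C@H](C/C=C\C/C=C\CC)C#C)/C=C/[C@H]1C[C@@H]1[C@H]1CCCC(=O)O1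
F8 | step 15 | (1S,2S)-2-[(2R)-6-oxooxan-2-yl]cyclopropane-1-carbaldehyde | O=C[C@H]1C[C@@H]1[C@H]1CCCC(=O)O1
F9 | step 15 | 9′-hydroxy analogue of 20, C9′ epimers | CC/C=C\C/C=C\C[C@H](O)[C@@H](O[C@H](C/C=C\C/C=C\CC)/C=C/C(O)[C@H]1C[C@@H]1[C@H]1CCCC(=O)O1)/C=C/[C@H]1C[C@@H]1[C@H]1CCCC(=O)O1
F10 | step 3 | tert-butyl (5Z,8S)-9-chloro-8-hydroxynon-5-enoate | ClC[C@@H](O)C/C=C\CCCC(=O)OC(C)(C)C
F11 | step 3 | (6R)-6-[(1S,2S)-2-(chloromethyl)cyclopropyl]oxan-2-one | ClC[C@H]1C[C@@H]1[C@H]1CCCC(=O)O1
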